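The 2(5H)-furanone is disconnected at the bond between its carbonyl carbon (C16, labdane numbering) and the alkene carbon C13 that carries the side chain. C13 lies between a CH2 (C12) and a =CH–CH2O arm (C14–C15), so the ring is a masked allene C12=C13=C14 plus CO. Ruthenium-catalysed cyclocarbonylation of a 2,3-allenol delivers an alkoxycarbonyl group to the central allene carbon, closing the lactone, installing C16 and fixing the alkene in one operation. The allenol comes in one step from a C12 aldehyde cut from trans-communic acid, whose exocyclic C8 methylene has first been turned into the equatorial carboxyl; both acids travel as PMB esters.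

Key step: step 8

Assumptions: trans-communic acid (1) is bought as the single natural enantiomer from natural-product suppliers; labdane numbering is used throughout. The C12 centre of 12 and the allene axis of 13 form as epimer mixtures, which is immaterial because both elements disappear in step 8.

Step 1
Reactants: 1 trans-communic acid (labda-8(17),12E,14-trien-19-oic acid)
Product: 3 12,12-dimethoxy-13,14,15,16-tetranorlabd-8(17)-en-19-oic acid, via C12 aldehyde 2 (not isolated)
Conditions: O3 (1.0 equiv, standardised CH2Cl2 solution), CH2Cl2/MeOH, −78 °C; Me2S, −78 °C → rt; then TsOH·H2O (cat.), MeOH, rt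
Reagents that add atoms: methanol, CO (both methoxy groups of 3); ozone, [O-][O+]=O (aldehyde oxygen of intermediate 2 only)
Why: Chemoselective ozonolysis with reductive work-up (Criegee mechanism) and in-pot acid-catalysed acetalisation: electrophilic ozone should cleave the trisubstituted, diene-conjugated C12=C13 bond ahead of the 1,1-disubstituted C8=C17 and monosubstituted C14=C15 bonds when one equivalent is delivered at −78 °C, the hindered axial C19 acid is not esterified by MeOH/TsOH at room temperature, and no stereocentre is touched because C9 is β to the new aldehyde.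

Step 2
Reactants: 3 12,12-dimethoxy-13,14,15,16-tetranorlabd-8(17)-en-19-oic acid
Product: 5 17-hydroxy-12,12-dimethoxy-13,14,15,16-tetranorlabdan-19-oic acid with the CH2OH group β (axial) on C8 and H-8 α, via alkylborane 4 (not isolated)
Conditions: 9-BBN (3 equiv), THF, 0 → 65 °C; then aq. NaOH, 30 % H2O2, 0 °C → rt; acidify to pH 5
Reagents that add atoms: hydrogen peroxide, OO (oxygen on C17); 9-BBN, B1C2CCCC1CCC2 (boron of intermediate 4 only)
Why: Anti-Markovnikov hydroboration–oxidation: the first equivalent of 9-BBN is consumed by the acid as an acyloxyborane that 9-BBN reduces only sluggishly, boron adds to C17 and hydrogen to C8 from the α face opposite the axial C10 methyl, so the CH2OH group is expected axial (β); this configuration is provisional and is corrected in step 3.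

Step 3
Reactants: 5 17-hydroxy acetal acid (8β-CH2OH)
Product: 7 12,12-dimethoxy-17-oxo-13,14,15,16-tetranorlabdan-19-oic acid with the formyl group α (equatorial) on C8 and H-8 β, via 8β-formyl epimer 6 (not isolated)
Conditions: Dess–Martin periodinane, pyridine, CH2Cl2, 0 °C → rt; then K2CO3 (3 equiv), MeOH, rt; acidify to pH 5
Reagents that add atoms: none
Why: Dess–Martin oxidation followed by base-mediated epimerisation through the enolate: the formyl group leaves the axial position, where it is 1,3-diaxial to the C10 methyl, for the equatorial α position trans to the C9 side chain, so C8 is set under thermodynamic control as 8R, and any 8α-CH2OH epimer from step 2 converges on the same aldehyde.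

Step 4
Reactants: 7 8α-formyl acetal acid
Product: 8 12,12-dimethoxy-13,14,15,16-tetranorlabdane-17,19-dioic acid (8α-CO2H, H-8 β)
Conditions: NaClO2, NaH2PO4, 2-methyl-2-butene, t-BuOH/H2O, 0 °C
Reagents that add atoms: sodium chlorite, [Na+].[O-]Cl=O
Why: Pinnick oxidation: chlorous acid converts the aldehyde into the acid without disturbing C8 (already the stable epimer), 2-methyl-2-butene scavenges HOCl, and the cold phosphate buffer (pH about 4–5) should leave the dimethyl acetal intact.

Step 5
Reactants: 8 acetal diacid
Product: 9 bis(4-methoxybenzyl) 12,12-dimethoxy-13,14,15,16-tetranorlabdane-17,19-dioate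
Conditions: PMBCl (2.5 equiv), Cs2CO3, TBAI (cat.), DMF, rt → 40 °C
Reagents that add atoms: 4-methoxybenzyl chloride, COc1ccc(CCl)cc1
Why: Double O-alkylation of the caesium carboxylates (SN2 at the benzylic chloride): bond formation takes place at oxygen, away from the hindered C4 centre, so the axial neopentyl-type C19 acid should be esterified as readily as the C17 acid, and the acetal is inert to base.

Step 6
Reactants: 9 bis-PMB ester acetal
Product: 10 bis(4-methoxybenzyl) 12-oxo-13,14,15,16-tetranorlabdane-17,19-dioate (side chain C9–CH2–CHO)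
Conditions: 1 M aq. HCl, THF, rt
Reagents that add atoms: water, O
Why: Acid-catalysed acetal hydrolysis: dilute aqueous acid at room temperature unmasks the aldehyde, while PMB esters, which need strong acid such as TFA, survive.

Step 7
Reactants: 10 C12 aldehyde bis-PMB ester; 11 propargyl alcohol
Product: 13 bis(4-methoxybenzyl) 15-hydroxy-16-norlabda-12,13-diene-17,19-dioate (2,3-allenol: C9–CH2–CH=C=CH–CH2OH), via propargylic amine 12 (not isolated)
Conditions: 11 (1.5 equiv), morpholine (1.4 equiv), ZnI2 (0.8 equiv), toluene, 130 °C, sealed tube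
Reagents that add atoms: morpholine, C1COCCN1 (amine ring of intermediate 12 only)
Why: Crabbé-type allenation of a terminal alkyne with an aldehyde: zinc-mediated three-component aldehyde–alkyne–amine coupling gives the propargylic amine, zinc activation of the alkyne triggers a 1,5-hydride shift from a morpholine α-CH2 to C14, and β-elimination of the cyclic imine forms the C12=C13=C14 allene with the free hydroxyl on C15; the allene axis is uncontrolled and irrelevant.

Step 8
Reactants: 13 2,3-allenol bis-PMB ester
Product: 14 bis(4-methoxybenzyl) labd-13-en-16,15-olide-17,19-dioate (3-substituted 2(5H)-furanone)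
Conditions: Ru3(CO)12 (3 mol %), Et3N (1.5 equiv), CO (10 atm), 1,4-dioxane, 100 °C
Reagents that add atoms: carbon monoxide, [C-]#[O+]
Why: Ruthenium-catalysed cyclocarbonylation of an α-allenic alcohol, the known Ru3(CO)12/Et3N/CO lactonisation of 2,3-dienols to 3-substituted 2(5H)-furanones: O–H activation on Ru(0), assisted by Et3N, gives a hydrido-alkoxide, CO inserts into Ru–O to give an alkoxycarbonyl–ruthenium hydride, this carbonyl carbon migrates to the central allene carbon C13 leaving ruthenium as an η3-allyl over C12–C13–C14, and C–H reductive elimination at C12 releases the product. The lactone closes in a 5-exo migratory insertion onto the C12=C13 π bond, the new C–C bond joining the oxygen-bound carbonyl carbon to the sp carbon C13. No stereocentre is created: the allene axis vanishes, and the five ring stereocentres are remote, C8 being already in its thermodynamic equatorial configuration so that Et3N at 100 °C cannot change it. Regioselectivity for the central carbon is enforced by the three-atom O–CH2–CH= tether, since only this mode gives a five-membered ring. The endocyclic position of the alkene (C13=C14) should follow from hydride return to the exocyclic allyl terminus C12 and, failing that, from Et3N/Ru–H equilibration of any α-alkylidene lactone to the conjugated, more stable butenolide. Chemoselectivity is secured because only the free primary hydroxyl can enter the cycle, the PMB esters being inert to Ru(0)/CO.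

Step 9
Reactants: 14 butenolide bis-PMB ester
Product: 15 labd-13-en-16,15-olide-17,19-dioic acid, the target
Conditions: TFA, anisole, CH2Cl2, 0 °C → rt
Reagents that add atoms: none
Why: Acidolysis of the 4-methoxybenzyl esters (SN1 cleavage, the PMB cation being trapped by anisole in a Friedel–Crafts alkylation): the butenolide and all stereocentres are stable to anhydrous TFA, so both acids should be freed in one operation.

Compound list

1 | trans-communic acid; (1S,4aR,5S,8aR)-1,4a-dimethyl-6-methylidene-5-[(2E)-3-methylpenta-2,4-dien-1-yl]decahydronaphthalene-1-carboxylic acid | C[C@]12CCC[C@](C)(C(=O)O)[C@@H]1CCC(=C)[C@@H]2C/C=C(\C)C=C | starting material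
2 | 12-oxo-13,14,15,16-tetranorlabd-8(17)-en-19-oic acid (side chain C9–CH2–CHO) | C[C@]12CCC[C@](C)(C(=O)O)[C@@H]1CCC(=C)[C@@H]2CC=O | intermediate
3 | 12,12-dimethoxy-13,14,15,16-tetranorlabd-8(17)-en-19-oic acid | C[C@]12CCC[C@](C)(C(=O)O)[C@@H]1CCC(=C)[C@@H]2CC(OC)OC | intermediate
4 | alkylborane: C17 bound to the boron of 9-BBN (CH2B group β on C8, H-8 α), the 19-carboxyl held as its O-(9-BBN) acyloxyborane | C[C@]12CCC[C@](C)(C(=O)OB3C4CCCC3CCC4)[C@@H]1CC[C@H](CB3C4CCCC3CCC4)[C@@H]2CC(OC)OC | intermediate
5 | (8S)-17-hydroxy-12,12-dimethoxy-13,14,15,16-tetranorlabdan-19-oic acid (8β-CH2OH axial, H-8 α) | C[C@]12CCC[C@](C)(C(=O)O)[C@@H]1CC[C@H](CO)[C@@H]2CC(OC)OC | intermediate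
6 | (8S)-12,12-dimethoxy-17-oxo-13,14,15,16-tetranorlabdan-19-oic acid (8β-CHO axial) | C[C@]12CCC[C@](C)(C(=O)O)[C@@H]1CC[C@H](C=O)[C@@H]2CC(OC)OC | intermediate
7 | (8R)-12,12-dimethoxy-17-oxo-13,14,15,16-tetranorlabdan-19-oic acid (8α-CHO equatorial, H-8 β) | C[C@]12CCC[C@](C)(C(=O)O)[C@@H]1CC[C@@H](C=O)[C@@H]2CC(OC)OC | intermediate
8 | (8R)-12,12-dimethoxy-13,14,15,16-tetranorlabdane-17,19-dioic acid | C[C@]12CCC[C@](C)(C(=O)O)[C@@H]1CC[C@@H](C(=O)O)[C@@H]2CC(OC)OC | intermediate
9 | bis(4-methoxybenzyl) (8R)-12,12-dimethoxy-13,14,15,16-tetranorlabdane-17,19-dioate | C[C@]12CCC[C@](C)(C(=O)OCc3ccc(OC)cc3)[C@@H]1CC[C@@H](C(=O)OCc3ccc(OC)cc3)[C@@H]2CC(OC)OC | intermediate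
10 | bis(4-methoxybenzyl) (8R)-12-oxo-13,14,15,16-tetranorlabdane-17,19-dioate | C[C@]12CCC[C@](C)(C(=O)OCc3ccc(OC)cc3)[C@@H]1CC[C@@H](C(=O)OCc3ccc(OC)cc3)[C@@H]2CC=O | intermediate
11 | propargyl alcohol (prop-2-yn-1-ol) | C#CCO | starting material
12 | bis(4-methoxybenzyl) 15-hydroxy-12-(morpholin-4-yl)-16-norlabd-13-yne-17,19-dioate (C12 epimers) | C[C@]12CCC[C@](C)(C(=O)OCc3ccc(OC)cc3)[C@@H]1CC[C@@H](C(=O)OCc3ccc(OC)cc3)[C@@H]2CC(N3CCOCC3)C#CCO | intermediate
13 | bis(4-methoxybenzyl) 15-hydroxy-16-norlabda-12,13-diene-17,19-dioate (2,3-allenol, axis unassigned) | C[C@]12CCC[C@](C)(C(=O)OCc3ccc(OC)cc3)[C@@H]1CC[C@@H](C(=O)OCc3ccc(OC)cc3)[C@@H]2CC=C=CCO | intermediate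
14 | bis(4-methoxybenzyl) labd-13-en-16,15-olide-17,19-dioate | C[C@]12CCC[C@](C)(C(=O)OCc3ccc(OC)cc3)[C@@H]1CC[C@@H](C(=O)OCc3ccc(OC)cc3)[C@@H]2CCC1=CCOC1=O | intermediate
15 | (1S,4aR,5S,6R,8aR)-1,4a-dimethyl-5-[2-(2-oxo-2,5-dihydrofuran-3-yl)ethyl]decahydronaphthalene-1,6-dicarboxylic acid (labd-13-en-16,15-olide-17,19-dioic acid) | C[C@]12CCC[C@](C)(C(=O)O)[C@@H]1CC[C@@H](C(=O)O)[C@@H]2CCC1=CCOC1=O | target

Total step count: 9. Longest linear sequence: 9 steps (1 → 15).

Steps most likely to fail

Step 8 (key step). The alkoxycarbonyl–ruthenium insertion may be slow on a 1,3-disubstituted allene, so that ruthenium-hydride isomerisation of the allene to a conjugated diene, or hydrogen return to C14 without later alkene migration, competes with clean lactone formation. The fallback brings the lactone ring in preformed and sets out from aldehyde 10. Wittig olefination with the commercial stabilised ylide 3-(triphenylphosphoranylidene)oxolan-2-one (toluene, 80 °C) should give the (E)-α-alkylidene-γ-butyrolactone F1. Rhodium-catalysed alkene isomerisation (RhCl3·3H2O cat., EtOH, 70 °C) is then expected to move the exocyclic C12=C13 bond into the ring, to the conjugated and more stable C13=C14 position. This returns to the route at 14.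

Step 7. The three-component coupling may stall at the propargylic amine, the α-unbranched aldehyde may be diverted into enamine and aldol self-condensation, or the PMB esters may be eroded by ZnI2 at 130 °C. The fallback builds the allene by a sigmatropic route at low temperature and sets out from aldehyde 10. Addition of the lithium acetylide of tert-butyldimethyl(prop-2-yn-1-yloxy)silane (n-BuLi, THF, −78 °C; the aldehyde reacts far faster than the esters) should give the propargylic alcohol F2. Mitsunobu displacement with 2-nitrobenzenesulfonylhydrazine (PPh3, DEAD, THF, −15 °C) gives the propargylic sulfonylhydrazine F3 (not isolated). On warming to room temperature F3 loses the sulfinic acid to give the propargylic diazene F4 (not isolated). Retro-ene loss of nitrogen (Myers allene synthesis) then delivers the allenyl silyl ether F5. Desilylation (TBAF, AcOH, THF, 0 °C) returns to the route at 13.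

Step 1. Ozone may attack the C8=C17 methylene or the terminal vinyl group competitively, leading to over-cleavage or to partial cleavage of the diene. The fallback removes the need for selectivity and sets out from 1. Exhaustive ozonolysis (excess O3, CH2Cl2/MeOH, −78 °C; Me2S) cleaves all three alkenes to give the keto aldehyde F6 (not isolated). Acetalisation in the same pot (TsOH cat., MeOH; the aldehyde reacts in preference to the hindered C8 ketone, and any ketal is lost on aqueous work-up) gives the keto acetal F7. Wittig methylenation of the C8 ketone (Ph3PCH3Br, KOt-Bu, 3 equiv, THF, rt; the C9 side chain stays in its equatorial, thermodynamic orientation) restores the exocyclic methylene and returns to the route at 3.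

Further compounds

F1 | step 8 | bis(4-methoxybenzyl) (12E)-labd-12-en-16,15-olide-17,19-dioate ((E)-α-alkylidene-γ-butyrolactone) | C[C@]12CCC[C@](C)(C(=O)OCc3ccc(OC)cc3)[C@@H]1CC[C@@H](C(=O)OCc3ccc(OC)cc3)[C@@H]2C/C=C1\CCOC1=O
F2 | step 7 | bis(4-methoxybenzyl) 15-(tert-butyldimethylsilyloxy)-12-hydroxy-16-norlabd-13-yne-17,19-dioate (C12 epimers) | C[C@]12CCC[C@](C)(C(=O)OCc3ccc(OC)cc3)[C@@H]1CC[C@@H](C(=O)OCc3ccc(OC)cc3)[C@@H]2CC(O)C#CCO[Si](C)(C)C(C)(C)C
F3 | step 7 | propargylic N-(2-nitrobenzenesulfonyl)hydrazine at C12 (Mitsunobu adduct of F2, not isolated) | C[C@]12CCC[C@](C)(C(=O)OCc3ccc(OC)cc3)[C@@H]1CC[C@@H](C(=O)OCc3ccc(OC)cc3)[C@@H]2CC(N(N)S(=O)(=O)c3ccccc3[N+](=O)[O-])C#CCO[Si](C)(C)C(C)(C)C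
F4 | step 7 | propargylic diazene at C12 (not isolated) | C[C@]12CCC[C@](C)(C(=O)OCc3ccc(OC)cc3)[C@@H]1CC[C@@H](C(=O)OCc3ccc(OC)cc3)[C@@H]2CC(N=N)C#CCO[Si](C)(C)C(C)(C)C
F5 | step 7 | bis(4-methoxybenzyl) 15-(tert-butyldimethylsilyloxy)-16-norlabda-12,13-diene-17,19-dioate (allenyl silyl ether) | C[C@]12CCC[C@](C)(C(=O)OCc3ccc(OC)cc3)[C@@H]1CC[C@@H](C(=O)OCc3ccc(OC)cc3)[C@@H]2CC=C=CCO[Si](C)(C)C(C)(C)C
F6 | step 1 | 8,12-dioxo-13,14,15,16,17-pentanorlabdan-19-oic acid (not isolated) | C[C@]12CCC[C@](C)(C(=O)O)[C@@H]1CCC(=O)[C@@H]2CC=O
F7 | step 1 | 12,12-dimethoxy-8-oxo-13,14,15,16,17-pentanorlabdan-19-oic acid | C[C@]12CCC[C@](C)(C(=O)O)[C@@H]1CCC(=O)[C@@H]2CC(OC)OC
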